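The seven-membered ring is cut at C7–C8 and C10–C1 (daucane numbering: C1 is the methyl-bearing ring-fusion carbon, C8 the methylene-bearing carbon). This (4+3) disconnection exploits the fact that the three contiguous functionalised ring carbons C8, C9 and C10 face the four-carbon unit C7–C6–C5–C1, which is the diene of an achiral 2-vinylcyclopentenone. One dirhodium-catalysed cyclopropanation/divinylcyclopropane Cope cascade closes the ring, sets the C1 quaternary centre and the C10 carbinol centre, and installs an ester on C8 (the later exocyclic methylene) and silyloxy groups on C9 and C10 (the later cis-diol). Its precursors are 3-methyl-2-vinylcyclopent-2-enone and a (Z)-bis(silyloxy)vinyl diazoacetate.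

Key step: step 5

Remarks:
- Ring atoms carry daucane numbers in all names: five-membered ring C1–C5, seven-membered ring C1 and C5–C10, C14 on C8, C15 the methyl on C1, C11–C13 the isopropyl group. α is the face opposite to C15. TBS = tert-butyldimethylsilyl.
- Compounds 1, 2, 4 and 5 are taken as commercial.
- Assumption: Rh2(S-PTAD)4 is assumed to give the C1 configuration drawn; if its sense of induction is the opposite, the mirror-image catalyst Rh2(R-PTAD)4 is used.

Step 1
Reactants: 1 2-bromo-3-methylcyclopent-2-en-1-one; 2 potassium vinyltrifluoroborate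
Product: 3 3-methyl-2-vinylcyclopent-2-en-1-one
Conditions: PdCl2(dppf)·CH2Cl2 (3 mol %), Cs2CO3, THF–H2O, 70 °C
Reagents that add atoms: none
Why: Suzuki–Miyaura coupling, in which the electron-poor α-bromo enone adds readily to zerovalent palladium; no stereocentre is formed.

Step 2
Reactants: 4 methyl 2-(TBS-oxy)acetate; 5 methyl acetate
Product: 6 methyl 4-(TBS-oxy)-3-oxobutanoate
Conditions: LiN(iPr)2 (2.2 equiv), 5 (2.2 equiv), THF, −78 °C; then 4, −78 to −20 °C; AcOH quench
Reagents that add atoms: none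
Why: Crossed Claisen condensation, in which the lithium enolate of methyl acetate acylates the more electrophilic α-silyloxy ester and the second equivalent of enolate stores the product as its enolate.

Step 3
Reactants: 6 methyl 4-(TBS-oxy)-3-oxobutanoate
Product: 7 methyl 4-(TBS-oxy)-2-diazo-3-oxobutanoate
Conditions: 4-acetamidobenzenesulfonyl azide, Et3N, MeCN, 0 °C to rt
Reagents that add atoms: 4-acetamidobenzenesulfonyl azide, CC(=O)Nc1ccc(cc1)S(=O)(=O)N=[N+]=[N-]
Why: Regitz diazo transfer to the doubly activated methylene of the β-keto ester.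

Step 4
Reactants: 7 methyl 4-(TBS-oxy)-2-diazo-3-oxobutanoate
Product: 8 methyl (Z)-3,4-bis(TBS-oxy)-2-diazobut-3-enoate
Conditions: TBSOTf, Et3N, CH2Cl2, 0 °C
Reagents that add atoms: tert-butyldimethylsilyl trifluoromethanesulfonate, CC(C)(C)[Si](C)(C)OS(=O)(=O)C(F)(F)F
Why: Soft enolisation and O-silylation toward the only enolisable CH2, where allylic strain against the diazoester unit should place the two silyloxy groups cis ((Z)-enediol bis-silyl ether).

Step 5
Reactants: 3 3-methyl-2-vinylcyclopent-2-en-1-one; 8 methyl (Z)-3,4-bis(TBS-oxy)-2-diazobut-3-enoate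
Product: 10 methyl 9,10α-bis(TBS-oxy)-4-oxo-11,12,13-trinordauca-5,8-dien-14-oate, via cis-divinylcyclopropane 9 (not isolated)
Conditions: Rh2(S-PTAD)4 (dirhodium tetrakis[(S)-(1-adamantyl)(N-phthalimido)acetate], 1 mol %), 3 (2 equiv), slow addition of 8, hexanes–toluene, −20 °C to rt; then 80 °C
Reagents that add atoms: none
Why: The dirhodium carbenoid from 8 cyclopropanates the vinyl group of 3 with the silyloxyvinyl donor cis to the cyclopentenyl group (C7–C8 bond), and the cis-divinylcyclopropane 9 then undergoes a Cope rearrangement through a boat transition state in which the C6–C8 bond breaks and the C10–C1 bond forms. The closest known reaction type is the tandem cyclopropanation/Cope formal (4+3) cycloaddition of silyloxyvinyl diazoacetates with dienes, including 2-methyl-1-vinylcycloalkenes that give angular-methyl quaternary centres. The three-membered ring is closed by (2+1) carbene addition and the seven-membered ring by a [3,3]-sigmatropic ring expansion, not by an ionic cyclisation. The C1 quaternary centre is controlled by the catalyst, because the face of the vinyl group that is cyclopropanated fixes the face of the cyclopentene reached in the boat transition state; C10 is controlled by the (Z)-enol ether geometry, the outward silyloxy group ending trans to the inward C1 methyl (10α-oxygen, 1β-methyl). The step needs attack at the monosubstituted vinyl group and not at the enone alkene or carbonyl, cis-divinyl geometry and one alkene face; these should be secured by the hindered, electron-poor tetrasubstituted enone, by the donor/acceptor carbenoid and by the chiral carboxylate ligands.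

Step 6
Reactants: 10 methyl 9,10α-bis(TBS-oxy)-4-oxo-11,12,13-trinordauca-5,8-dien-14-oate
Product: 11 methyl 9,10α-bis(TBS-oxy)-4-hydroxydauca-5,8-dien-14-oate (C4 epimers)
Conditions: iPrMgCl, anhydrous CeCl3, THF, −78 °C; H2O quench
Reagents that add atoms: isopropylmagnesium chloride, CC(C)[Mg]Cl
Why: 1,2-Addition of the weakly basic organocerium reagent to the enone carbonyl, the vinylogous carbonate ester being far less electrophilic; the configuration of the new carbinol centre is immaterial because step 7 erases it.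

Step 7
Reactants: 11 methyl 9,10α-bis(TBS-oxy)-4-hydroxydauca-5,8-dien-14-oate
Product: 12 methyl 9,10α-bis(TBS-oxy)-6-oxodauca-4,8-dien-14-oate
Conditions: pyridinium chlorochromate C5H5NH[CrO3Cl], NaOAc, 4 Å MS, CH2Cl2, rt
Reagents that add atoms: none
Why: Babler–Dauben oxidative transposition, in which the chromate ester of the tertiary allylic alcohol shifts [3,3] to C6 and is oxidised to the tetrasubstituted enone.

Step 8
Reactants: 12 methyl 9,10α-bis(TBS-oxy)-6-oxodauca-4,8-dien-14-oate
Product: 13 methyl 9,10α-bis(TBS-oxy)-4β,5β-epoxy-6-oxodauc-8-en-14-oate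
Conditions: tBuOOH (anhydrous, in decane), DBU, CH2Cl2, 0 °C to rt
Reagents that add atoms: tert-butyl hydroperoxide, CC(C)(C)OO
Why: Weitz–Scheffer nucleophilic epoxidation, in which tert-butylperoxide should add to C4 on the β face because the α face of the planar enone is screened by C10 and its pseudoaxial silyloxy group while the β face carries only the C1 methyl, and the enolate closes to the 4β,5β-epoxide.

Step 9
Reactants: 13 methyl 9,10α-bis(TBS-oxy)-4β,5β-epoxy-6-oxodauc-8-en-14-oate
Product: 15 methyl 9,10α-bis(TBS-oxy)-4β-hydroxy-6-oxo-5α-dauc-8-en-14-oate, via cis-fused hydroxy ketone 14 (not isolated)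
Conditions: SmI2 (2.5 equiv), THF–MeOH, −78 °C; then Et3N, MeOH, rt
Reagents that add atoms: none
Why: Reductive cleavage of the α,β-epoxy ketone at the Cα–O bond by electron transfer from SmI2 keeps the 4β C–O bond; enolate protonation on the open β face should first give cis-fused 14, which equilibrates through the enol to trans-fused 15, where C6 is anti to the isopropyl group and the 4β-hydroxyl can hydrogen-bond to the ketone.

Step 10
Reactants: 15 methyl 9,10α-bis(TBS-oxy)-4β-hydroxy-6-oxo-5α-dauc-8-en-14-oate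
Product: 16 methyl 9,10α-bis(TBS-oxy)-4β,6α-dihydroxy-5α-dauc-8-en-14-oate
Conditions: Me4NBH(OAc)3, MeCN–AcOH, −30 °C
Reagents that add atoms: none
Why: Saksena–Evans reduction, in which the C4 hydroxyl binds the borohydride and delivers hydride to the β face of the C6 ketone to give the 6α-alcohol; only the trans-fused epimer has hydroxyl and ketone syn on the five-membered ring, so any residual 14 should be funnelled through 15 in the acidic medium.

Step 11
Reactants: 16 methyl 9,10α-bis(TBS-oxy)-4β,6α-dihydroxy-5α-dauc-8-en-14-oate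
Product: 18 4β,6α-dihydroxy-10α-(TBS-oxy)-5α-dauc-8(14)-en-9-one, via allylic alcohol 17 (not isolated)
Conditions: iBu2AlH (excess), CH2Cl2, −78 to 0 °C; then aq oxalic acid, THF, 0 °C to rt
Reagents that add atoms: none
Why: Reduction of the vinylogous carbonate ester to allylic alcohol 17, then acid-induced loss of the C14 hydroxyl assisted by the silyl enol ether and loss of the silyl group, gives the α-methylene ketone (reduction–elimination of a β-keto ester enol ether); the hindered C10 silyl ether and the tertiary alcohol should survive the mild acid.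

Step 12
Reactants: 18 4β,6α-dihydroxy-10α-(TBS-oxy)-5α-dauc-8(14)-en-9-one
Product: 19 4β-hydroxy-6α-(3-methylbutanoyloxy)-10α-(TBS-oxy)-5α-dauc-8(14)-en-9-one
Conditions: (iPrCH2CO)2O, pyridine, DMAP (cat.), CH2Cl2, 0 °C
Reagents that add atoms: 3-methylbutanoic anhydride, CC(C)CC(=O)OC(=O)CC(C)C
Why: DMAP-catalysed acylation of the only secondary hydroxyl, the tertiary C4 hydroxyl being unreactive under these conditions.

Step 13
Reactants: 19 4β-hydroxy-6α-(3-methylbutanoyloxy)-10α-(TBS-oxy)-5α-dauc-8(14)-en-9-one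
Product: 20 6α-(3-methylbutanoyloxy)-10α-(TBS-oxy)-5α-dauc-8(14)-ene-4β,9α-diol
Conditions: NaBH4, CeCl3·7H2O, MeOH, −78 °C
Reagents that add atoms: none
Why: Luche 1,2-reduction of the α-methylene ketone, in which hydride should attack C9 anti to the adjacent pseudoaxial 10α-silyloxy group (Felkin–Anh control, polar and steric) to give the 9α-alcohol cis to the C10 oxygen, the isovalerate being inert at −78 °C.

Step 14
Reactants: 20 6α-(3-methylbutanoyloxy)-10α-(TBS-oxy)-5α-dauc-8(14)-ene-4β,9α-diol
Product: 21 6α-(3-methylbutanoyloxy)-5α-dauc-8(14)-ene-4β,9α,10α-triol (target)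
Conditions: HF·pyridine, pyridine, THF, 0 °C to rt
Reagents that add atoms: none
Why: Fluoride cleavage of the last silyl ether; buffered HF·pyridine should leave the ester, the allylic alcohol and the tertiary alcohol untouched.

Compound list
1 | 2-bromo-3-methylcyclopent-2-en-1-one | CC1=C(Br)C(=O)CC1 | starting material
2 | potassium vinyltrifluoroborate | C=C[B-](F)(F)F.[K+] | starting material
3 | 3-methyl-2-vinylcyclopent-2-en-1-one | C=CC1=C(C)CCC1=O | intermediate
4 | methyl 2-(TBS-oxy)acetate | COC(=O)CO[Si](C)(C)C(C)(C)C | starting material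
5 | methyl acetate | COC(C)=O | starting material
6 | methyl 4-(TBS-oxy)-3-oxobutanoate | COC(=O)CC(=O)CO[Si](C)(C)C(C)(C)C | intermediate
7 | methyl 4-(TBS-oxy)-2-diazo-3-oxobutanoate | COC(=O)C(=[N+]=[N-])C(=O)CO[Si](C)(C)C(C)(C)C | intermediate
8 | methyl (Z)-3,4-bis(TBS-oxy)-2-diazobut-3-enoate | COC(=O)C(=[N+]=[N-])/C(O[Si](C)(C)C(C)(C)C)=C/O[Si](C)(C)C(C)(C)C | intermediate
9 | methyl 1-[(Z)-1,2-bis(TBS-oxy)vinyl]-2-(2-methyl-5-oxocyclopent-1-en-1-yl)cyclopropane-1-carboxylate, vinyl and cyclopentenyl groups cis | COC(=O)[C@]1(/C(O[Si](C)(C)C(C)(C)C)=C/O[Si](C)(C)C(C)(C)C)C[C@H]1C2=C(C)CCC2=O | intermediate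
10 | methyl 9,10α-bis(TBS-oxy)-4-oxo-11,12,13-trinordauca-5,8-dien-14-oate (1β-methyl) | COC(=O)C1=C(O[Si](C)(C)C(C)(C)C)[C@@H](O[Si](C)(C)C(C)(C)C)[C@@]2(C)CCC(=O)C2=CC1 | intermediate
11 | methyl 9,10α-bis(TBS-oxy)-4-hydroxydauca-5,8-dien-14-oate, both C4 epimers | COC(=O)C1=C(O[Si](C)(C)C(C)(C)C)[C@@H](O[Si](C)(C)C(C)(C)C)[C@@]2(C)CCC(O)(C(C)C)C2=CC1 | intermediate
12 | methyl 9,10α-bis(TBS-oxy)-6-oxodauca-4,8-dien-14-oate | COC(=O)C1=C(O[Si](C)(C)C(C)(C)C)[C@@H](O[Si](C)(C)C(C)(C)C)[C@@]2(C)CCC(C(C)C)=C2C(=O)C1 | intermediate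
13 | methyl 9,10α-bis(TBS-oxy)-4β,5β-epoxy-6-oxodauc-8-en-14-oate | COC(=O)C1=C(O[Si](C)(C)C(C)(C)C)[C@@H](O[Si](C)(C)C(C)(C)C)[C@@]2(C)CC[C@]3(C(C)C)O[C@]23C(=O)C1 | intermediate
14 | methyl 9,10α-bis(TBS-oxy)-4β-hydroxy-6-oxo-5β-dauc-8-en-14-oate (cis-fused) | COC(=O)C1=C(O[Si](C)(C)C(C)(C)C)[C@@H](O[Si](C)(C)C(C)(C)C)[C@@]2(C)CC[C@@](O)(C(C)C)[C@H]2C(=O)C1 | intermediate
15 | methyl 9,10α-bis(TBS-oxy)-4β-hydroxy-6-oxo-5α-dauc-8-en-14-oate (trans-fused) | COC(=O)C1=C(O[Si](C)(C)C(C)(C)C)[C@@H](O[Si](C)(C)C(C)(C)C)[C@@]2(C)CC[C@@](O)(C(C)C)[C@@H]2C(=O)C1 | intermediate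
16 | methyl 9,10α-bis(TBS-oxy)-4β,6α-dihydroxy-5α-dauc-8-en-14-oate | COC(=O)C1=C(O[Si](C)(C)C(C)(C)C)[C@@H](O[Si](C)(C)C(C)(C)C)[C@@]2(C)CC[C@@](O)(C(C)C)[C@@H]2[C@@H](O)C1 | intermediate
17 | 9,10α-bis(TBS-oxy)-5α-dauc-8-ene-4β,6α,14-triol | OCC1=C(O[Si](C)(C)C(C)(C)C)[C@@H](O[Si](C)(C)C(C)(C)C)[C@@]2(C)CC[C@@](O)(C(C)C)[C@@H]2[C@@H](O)C1 | intermediate
18 | 4β,6α-dihydroxy-10α-(TBS-oxy)-5α-dauc-8(14)-en-9-one | C=C1C[C@H](O)[C@@H]2[C@](C)(CC[C@@]2(O)C(C)C)[C@H](O[Si](C)(C)C(C)(C)C)C1=O | intermediate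
19 | 4β-hydroxy-6α-(3-methylbutanoyloxy)-10α-(TBS-oxy)-5α-dauc-8(14)-en-9-one | C=C1C[C@H](OC(=O)CC(C)C)[C@@H]2[C@](C)(CC[C@@]2(O)C(C)C)[C@H](O[Si](C)(C)C(C)(C)C)C1=O | intermediate
20 | 6α-(3-methylbutanoyloxy)-10α-(TBS-oxy)-5α-dauc-8(14)-ene-4β,9α-diol | C=C1C[C@H](OC(=O)CC(C)C)[C@@H]2[C@](C)(CC[C@@]2(O)C(C)C)[C@H](O[Si](C)(C)C(C)(C)C)[C@@H]1O | intermediate
21 | 6α-(3-methylbutanoyloxy)-5α-dauc-8(14)-ene-4β,9α,10α-triol | C=C1C[C@H](OC(=O)CC(C)C)[C@@H]2[C@](C)(CC[C@@]2(O)C(C)C)[C@H](O)[C@@H]1O | target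

Total steps: 14. Longest linear sequence: 13 steps (steps 2–14, from 4).

Steps most likely to fail

Step 5. The electrophilic carbenoid may dimerise or form a carbonyl ylide faster than it cyclopropanates the vinyl group of the electron-poor dienone. The catalyst may also discriminate poorly between the two faces of a diene that carries a Lewis-basic ketone. Fallback, from 1 back to 10: the ketone is masked before the cascade. Ketalisation of 1 with ethane-1,2-diol (TsOH, benzene, azeotropic removal of water) should give 6-bromo-7-methyl-1,4-dioxaspiro[4.4]non-6-ene F1. Suzuki–Miyaura coupling of F1 with 2 should give the electron-richer 7-methyl-6-vinyl-1,4-dioxaspiro[4.4]non-6-ene F2. The same dirhodium cascade with 8 should give the cycloadduct ethylene ketal F3. PPTS in wet acetone should remove the dioxolane, to which the push–pull silyl enol ether is stable, and return 10.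

Step 8. The peroxide anion may add too slowly to the tetrasubstituted, isopropyl-bearing β-carbon, may add from both faces, or the base may move the C8=C9 bond through the C7 enolate. Fallback, from 12 back to 13: the epoxide is made by electrophilic oxidation of the electron-rich alkene of the reduced enone. Luche reduction of 12, with hydride from the open β face, should give the 6α-allylic alcohol F4. Me3SiCl and imidazole should give its trimethylsilyl ether F5. DMDO in acetone should epoxidise the tetrasubstituted alkene anti to the 6α-silyloxy group and to C10, giving the 4β,5β-epoxy silyl ether F6. K2CO3 in MeOH at 0 °C should free the epoxy alcohol F7, and DMP oxidation returns 13.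

Step 13. Hydride delivery at C9 may be unselective, or may prefer the α face because of the syn-axial C1 methyl, and give the 9β-alcohol. Fallback, from 19 back to 20: the 9β-alcohol F8 formed under the same reduction conditions is inverted by a Mitsunobu reaction with chloroacetic acid (PPh3, diisopropyl azodicarboxylate) to the 9α-chloroacetate F9. The chloroacetate is then removed selectively with thiourea and NaHCO3 in EtOH, in the presence of the isovalerate, to give 20.

Further compounds
F1 | step 5 | 6-bromo-7-methyl-1,4-dioxaspiro[4.4]non-6-ene | CC1=C(Br)C2(CC1)OCCO2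
F2 | step 5 | 7-methyl-6-vinyl-1,4-dioxaspiro[4.4]non-6-ene | C=CC1=C(C)CCC12OCCO2
F3 | step 5 | methyl 9,10α-bis(TBS-oxy)-4,4-ethylenedioxy-11,12,13-trinordauca-5,8-dien-14-oate | COC(=O)C1=C(O[Si](C)(C)C(C)(C)C)[C@@H](O[Si](C)(C)C(C)(C)C)[C@@]2(C)CCC3(OCCO3)C2=CC1
F4 | step 8 | methyl 9,10α-bis(TBS-oxy)-6α-hydroxydauca-4,8-dien-14-oate | COC(=O)C1=C(O[Si](C)(C)C(C)(C)C)[C@@H](O[Si](C)(C)C(C)(C)C)[C@@]2(C)CCC(C(C)C)=C2[C@@H](O)C1
F5 | step 8 | methyl 9,10α-bis(TBS-oxy)-6α-(trimethylsilyloxy)dauca-4,8-dien-14-oate | COC(=O)C1=C(O[Si](C)(C)C(C)(C)C)[C@@H](O[Si](C)(C)C(C)(C)C)[C@@]2(C)CCC(C(C)C)=C2[C@@H](O[Si](C)(C)C)C1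
F6 | step 8 | methyl 9,10α-bis(TBS-oxy)-4β,5β-epoxy-6α-(trimethylsilyloxy)dauc-8-en-14-oate | COC(=O)C1=C(O[Si](C)(C)C(C)(C)C)[C@@H](O[Si](C)(C)C(C)(C)C)[C@@]2(C)CC[C@]3(C(C)C)O[C@]23[C@@H](O[Si](C)(C)C)C1
F7 | step 8 | methyl 9,10α-bis(TBS-oxy)-4β,5β-epoxy-6α-hydroxydauc-8-en-14-oate | COC(=O)C1=C(O[Si](C)(C)C(C)(C)C)[C@@H](O[Si](C)(C)C(C)(C)C)[C@@]2(C)CC[C@]3(C(C)C)O[C@]23[C@@H](O)C1
F8 | step 13 | 6α-(3-methylbutanoyloxy)-10α-(TBS-oxy)-5α-dauc-8(14)-ene-4β,9β-diol | C=C1C[C@H](OC(=O)CC(C)C)[C@@H]2[C@](C)(CC[C@@]2(O)C(C)C)[C@H](O[Si](C)(C)C(C)(C)C)[C@H]1O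
F9 | step 13 | 9α-(chloroacetoxy)-6α-(3-methylbutanoyloxy)-10α-(TBS-oxy)-5α-dauc-8(14)-en-4β-ol | C=C1C[C@H](OC(=O)CC(C)C)[C@@H]2[C@](C)(CC[C@@]2(O)C(C)C)[C@H](O[Si](C)(C)C(C)(C)C)[C@@H]1OC(=O)CCl
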